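(Its constants belong to no real substance, and the outcome is calculated.)

The target is the product you hope to find, and here it is judged by its share of target plus isomer of the product, not by its yield.

common to all: substrate 20 mM

|  | time | remark |
|---|---|---|
| winter | 3.0 min | plug flow through a tube for 3.0 min, no back-mixing |
| spring |  | one stirred flow tank at steady state, fed with the mixture as stated, mean residence time 30.0 min |
| summer |  | a single well-mixed tank run continuously and read at steady state, 3.0 min in it on average |
| dawn | 3.0 min | a closed flask charged with all of it at once and left for 3.0 min |

    substrate ⇌ target (K1 = 0.418, k1 = 0.0151 s⁻¹)
    2 substrate → homo dimer (k2 = 0.170 L mol⁻¹ s⁻¹)
    substrate ⇌ dormant form (K3 = 0.334, k3 = 0.00102 s⁻¹)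
    substrate ⇌ isomer of the product (K4 = 220, k4 = 0.00126 s⁻¹)
    target ⇌ isomer of the product (k5 = 0.00397 s⁻¹)

- in percentages every species weighs as the substrate in it: one homo dimer counts as two
- a doubled species enters its step squared and goes two at a time
- the stated concentrations are those of everything mixed, before any reaction; amounts are the same in each set-up
- run time (winter): 3.0 min

1. the set-up with the highest share of target in all that became target or isomer of the product, at the outlet or at the end ("none" if the first two lie within 2 percentage points) (winter / spring / summer / dawn / none)
2. share of target in all that became target or isomer of the product, at the outlet or at the end, winter
3. share of target in all that became target or isomer of the product, at the outlet or at the end, spring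
4. share of target in all that became target or isomer of the product, at the outlet or at the end, summer
5. share of target in all that became target or isomer of the product, at the outlet or at the end, dawn

Start with the tank of summer and write its steady balances. Target leaves by the outflow, by the back run to substrate and by the passage to isomer, so c(target)/c(substrate) is 0.331. Now divide the rate that makes target by the rate that makes isomer: c(substrate) cancels, and you need no time course. The homo dimer and the dormant form reach these two balances through c(substrate), so they cancel with it. What you carry is the leak constant, the rate of isomer making per unit of substrate with target at its equilibrium level, 0.175 min⁻¹.

With rapid equilibrium, the tank's selectivity factor is the equilibrium constant over residence time times leak constant, so the share is 44.3%. That is my ceiling, since the balance holds the ratio lower than 0.418. My floor uses that ratio and lets no isomer return: the odds are 0.714, a share of 41.7%. The back runs from isomer are far slower than the outflow, a fraction 0.00239 of it. Allowing twice that on the odds brings the ceiling down to 41.8%.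

My hand gives no number for dawn and winter, but I commit to summer.

The forecast also names summer: winter 35.8%, spring 7.2%, summer 41.7%, dawn 35.8%, since in the tank “its steady state holds target near its quasi-equilibrium level from the start”. Its summer figure stands close to both ends of my bracket, 41.7% and 41.8% .

The simulation puts summer first at 41.7%, close to both ends of the bracket , with winter at 35.6% and dawn at 35.6%. In dawn, substrate and target relax with a half-life of 0.226 min, short against the 3.0 min of the run. Substrate and isomer relax with 9.13 min, long against it. Carry the leak constant to the tank of spring, with its 30.0 min: the ceiling is 7.37%, and the floor, from its own ratio, is 7.02%. The spring tank reads 7.18% .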